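**Retrosynthetic overview**

- Chain atoms are labelled C1 (lactone C=O), C2 (quaternary C), C3 (ketone), C5 (lactone O–CH), C7 (spiro C), C9 (CH–OAc), C11 (oxane O–CH) and C12 (its CH3); the target is reached from its C4 epimer by equilibration next to the ketone.
- Ring C (carbocycle) opens at C2–C7 (β-keto-lactone enol plus C7 oxocarbenium ion) and ring B (δ-lactone) at O–C1 (5-OH plus acyl oxazolidinone); both close in one flask from an open-chain imide.
- Ring A (oxane) opens at O–C7 (11-OH plus C7 ketone) and is carried as the cyclic methyl ketal.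
- C4–C5 and C8–C9 are aldol bonds made with one β-ketoimide used twice (as C1–C4 and as C5–C8); C9–C12 is an aldehyde from a propionate aldol with acetaldehyde.
- Forward ring order: A (ketal), then B (lactone), then C (C2–C7 bond), then C4 epimerisation.

Assumption: the biosynthesis is taken as cyclisation of a linear hexaketide acyl chain (3,7-dioxo; 5-, 9-, 11-oxygenated), in which 11-OH adds to C7 (hemiketal), 5-OH acylates at C1 (lactone) and the C2 enol attacks the C7 oxocarbenium ion.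

**Route**

Step 1
Reactants: 1 (4S)-4-benzyl-3-propanoyl-1,3-thiazolidine-2-thione; 2 acetaldehyde
Product: 3 (4S)-4-benzyl-3-[(2R,3S)-3-hydroxy-2-methylbutanoyl]-1,3-thiazolidine-2-thione
Conditions: TiCl4 (1.05 equiv), i-Pr2NEt (1.1 equiv), CH2Cl2, 0 °C; then 2, −78 → 0 °C
Reagents that add atoms: none
Why: Crimmins titanium aldol of an N-acylthiazolidinethione with one equivalent each of TiCl4 and amine runs through the chelated chair transition state and gives the non-Evans syn adduct, which sets C10 (R) and C11 (S).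

Step 2
Reactants: 3 (4S)-4-benzyl-3-[(2R,3S)-3-hydroxy-2-methylbutanoyl]-1,3-thiazolidine-2-thione
Product: 4 (4S)-4-benzyl-3-[(2R,3S)-2-methyl-3-(triethylsilyloxy)butanoyl]-1,3-thiazolidine-2-thione
Conditions: TESOTf, 2,6-lutidine, CH2Cl2, −78 °C
Reagents that add atoms: triethylsilyl trifluoromethanesulfonate, CC[Si](CC)(CC)OS(=O)(=O)C(F)(F)F
Why: Silylation with a silyl triflate and a hindered base protects 11-OH as a TES ether that survives the next Lewis-acidic aldol and is removed by mild acid later, with no stereocentre touched.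

Step 3
Reactants: 4 (4S)-4-benzyl-3-[(2R,3S)-2-methyl-3-(triethylsilyloxy)butanoyl]-1,3-thiazolidine-2-thione
Product: 5 (2R,3S)-2-methyl-3-(triethylsilyloxy)butanal
Conditions: i-Bu2AlH (1.2 equiv), CH2Cl2, −78 °C; aq. potassium sodium tartrate
Reagents that add atoms: none
Why: Partial reduction of the N-acylthiazolidinethione stops at the aldehyde because the aluminium hemithioaminal is stable at −78 °C (Crimmins auxiliary removal), and the α-centre is not epimerised.

Step 4
Reactants: 6 (4S)-4-benzyl-3-propanoyl-1,3-oxazolidin-2-one; 7 propanal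
Product: 8 (4S)-4-benzyl-3-[(2S,3R)-3-hydroxy-2-methylpentanoyl]-1,3-oxazolidin-2-one
Conditions: Bu2BOTf, Et3N, CH2Cl2, 0 °C; then 7, −78 → 0 °C; H2O2, MeOH, pH 7 buffer
Reagents that add atoms: none
Why: Evans boron aldol (Z-enolate, Zimmerman–Traxler chair) gives the syn adduct and sets the (2S) methyl centre that later becomes C2 and C6, while the carbinol centre is removed in step 5.

Step 5
Reactants: 8 (4S)-4-benzyl-3-[(2S,3R)-3-hydroxy-2-methylpentanoyl]-1,3-oxazolidin-2-one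
Product: 9 (4S)-4-benzyl-3-[(2S)-2-methyl-3-oxopentanoyl]-1,3-oxazolidin-2-one
Conditions: SO3·pyridine, DMSO, Et3N, CH2Cl2, −10 °C
Reagents that add atoms: none
Why: Parikh–Doering oxidation gives the β-ketoimide without epimerisation because A(1,3) strain keeps the C2–H out of alignment for enolisation.

Step 6
Reactants: 9 (4S)-4-benzyl-3-[(2S)-2-methyl-3-oxopentanoyl]-1,3-oxazolidin-2-one; 5 (2R,3S)-2-methyl-3-(triethylsilyloxy)butanal
Product: 10 (4S)-4-benzyl-3-[(2S,4S,5R,6S,7S)-5-hydroxy-2,4,6-trimethyl-3-oxo-7-(triethylsilyloxy)octanoyl]-1,3-oxazolidin-2-one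
Conditions: 9, TiCl4 (1.1 equiv), i-Pr2NEt (1.2 equiv), CH2Cl2, −10 °C; then 5, −78 °C
Reagents that add atoms: none
Why: Evans titanium-enolate aldol of the β-ketoimide (Z-enolate, chair transition state) gives the syn,syn adduct under control of the existing methyl centre, and its anti-Felkin preference towards the α-methyl aldehyde is matched, so C8 (S) and C9 (R) are set 6,8-syn, 8,9-syn and 9,10-anti.

Step 7
Reactants: 10 (4S)-4-benzyl-3-[(2S,4S,5R,6S,7S)-5-hydroxy-2,4,6-trimethyl-3-oxo-7-(triethylsilyloxy)octanoyl]-1,3-oxazolidin-2-one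
Product: 11 (4S)-4-benzyl-3-[(2S,4S,5R,6S,7S)-5-acetoxy-2,4,6-trimethyl-3-oxo-7-(triethylsilyloxy)octanoyl]-1,3-oxazolidin-2-one
Conditions: Ac2O, pyridine, DMAP (cat.), CH2Cl2, 0 °C
Reagents that add atoms: acetic anhydride, CC(=O)OC(C)=O
Why: DMAP-catalysed acylation installs the C9 acetate of the target early and also blocks lactonisation of 9-OH onto the imide, with no stereocentre touched.

Step 8
Reactants: 11 (4S)-4-benzyl-3-[(2S,4S,5R,6S,7S)-5-acetoxy-2,4,6-trimethyl-3-oxo-7-(triethylsilyloxy)octanoyl]-1,3-oxazolidin-2-one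
Product: 13 (4S)-4-benzyl-3-[(2S)-2-[(2S,3S,4R,5R,6S)-4-acetoxy-2-methoxy-3,5,6-trimethyloxan-2-yl]propanoyl]-1,3-oxazolidin-2-one, via hemiketal 12 (not isolated)
Conditions: PPTS (cat.), MeOH, rt
Reagents that add atoms: methanol, CO
Why: Acidic methanolysis removes the TES group and the freed 11-OH adds to the C7 ketone to give the six-membered hemiketal, which is trapped as the cyclic methyl ketal with axial OMe (anomeric effect); this is the biosynthetic hemiketalisation in stored form, and the temporary C7 centre is erased in step 11.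

Step 9
Reactants: 13 (4S)-4-benzyl-3-[(2S)-2-[(2S,3S,4R,5R,6S)-4-acetoxy-2-methoxy-3,5,6-trimethyloxan-2-yl]propanoyl]-1,3-oxazolidin-2-one
Product: 14 (2S,3S,4R,5R,6S)-2-methoxy-3,5,6-trimethyl-2-[(2R)-1-oxopropan-2-yl]oxan-4-yl acetate
Conditions: Cp2Zr(H)Cl (1.5 equiv), THF, rt
Reagents that add atoms: none
Why: Georg reduction, in which hydrozirconation of the exocyclic imide carbonyl gives a zirconated hemiaminal that releases the aldehyde on work-up while acetate and ketal are inert and C6 is kept.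

Step 10
Reactants: 9 (4S)-4-benzyl-3-[(2S)-2-methyl-3-oxopentanoyl]-1,3-oxazolidin-2-one; 14 (2S,3S,4R,5R,6S)-2-methoxy-3,5,6-trimethyl-2-[(2R)-1-oxopropan-2-yl]oxan-4-yl acetate
Product: 15 (4S)-4-benzyl-3-[(2S,4R,5R,6R)-6-[(2R,3S,4R,5R,6S)-4-acetoxy-2-methoxy-3,5,6-trimethyloxan-2-yl]-5-hydroxy-2,4-dimethyl-3-oxoheptanoyl]-1,3-oxazolidin-2-one
Conditions: 9, Sn(OTf)2 (1.3 equiv), Et3N (1.4 equiv), CH2Cl2, −20 °C; then 14, −78 °C
Reagents that add atoms: none
Why: Evans Sn(OTf)2 aldol of the β-ketoimide (Z-enolate, chair transition state) gives the anti,syn adduct, and the anti-Felkin preference of the Z-enolate towards 14 is matched, so C5 is set 5,6-anti as required, while C4 is formed syn to 5-OH (the epimer of the target, corrected in step 12) and C2 is lost to enolisation in step 11.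

Step 11
Reactants: 15 (4S)-4-benzyl-3-[(2S,4R,5R,6R)-6-[(2R,3S,4R,5R,6S)-4-acetoxy-2-methoxy-3,5,6-trimethyloxan-2-yl]-5-hydroxy-2,4-dimethyl-3-oxoheptanoyl]-1,3-oxazolidin-2-one
Product: 19 (4R)-4'-acetoxy-3',4,5',6,6',7-hexamethylspiro[2-oxabicyclo[2.2.2]octane-8,2'-oxane]-3,5-dione (C4 epimer of the target; chain labels 2R,4R,5S,6R,7S,8S,9R,10R,11S), via lactone 16 (not isolated), via silyl enol ether 17 (not isolated), via oxocarbenium triflate 18 (not isolated)
Conditions: Et3N (2.2 equiv), DMAP (cat.), CH2Cl2, rt; then TMSOTf (4 equiv), −78 → −30 °C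
Reagents that add atoms: none
Why: Proposed new method: Et3N/DMAP induces the known lactonisation of the δ-hydroxy-β-ketoimide (5-OH attacks C1, auxiliary leaves), TMSOTf then silylates the acidic β-keto-lactone enol and ionises the methyl ketal, and the silyl enol ether carbon C2 adds to the C7 oxocarbenium ion (closest known type: Noyori TMSOTf-mediated Mukaiyama addition of silyl enol ethers to ketals, here intramolecular); the tether from C5 fixes C2 (R), and axial attack on the half-chair that keeps C8-Me, C9-OAc and C11-Me pseudo-equatorial fixes C7 (S).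

Step 12
Reactants: 19 (4R)-4'-acetoxy-3',4,5',6,6',7-hexamethylspiro[2-oxabicyclo[2.2.2]octane-8,2'-oxane]-3,5-dione
Product: 20 CNP0257416.2, (4R,6S)-4'-acetoxy-3',4,5',6,6',7-hexamethylspiro[2-oxabicyclo[2.2.2]octane-8,2'-oxane]-3,5-dione (chain labels 2R,4S,5S,6R,7S,8S,9R,10R,11S)
Conditions: TsOH·H2O (0.2 equiv), CHCl3, 45 °C; recovered 19 recycled
Reagents that add atoms: none
Why: Acid-catalysed keto–enol equilibration (thermodynamic epimerisation) at C4, the only enolisable carbon of the C3 ketone, moves the methyl from the crowded cleft over the C6–C7 bridge to the open side facing the lactone ring oxygen and so gives the (4S) configuration; base is avoided because a C4 enolate could expel the lactone carboxylate.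

**Compound list**

1 | (4S)-4-benzyl-3-propanoyl-1,3-thiazolidine-2-thione | CCC(=O)N1[C@@H](Cc2ccccc2)CSC1=S | starting material
2 | acetaldehyde | CC=O | starting material
3 | (4S)-4-benzyl-3-[(2R,3S)-3-hydroxy-2-methylbutanoyl]-1,3-thiazolidine-2-thione | C[C@H](O)[C@@H](C)C(=O)N1[C@@H](Cc2ccccc2)CSC1=S | intermediate
4 | (4S)-4-benzyl-3-[(2R,3S)-2-methyl-3-(triethylsilyloxy)butanoyl]-1,3-thiazolidine-2-thione | C[C@H](O[Si](CC)(CC)CC)[C@@H](C)C(=O)N1[C@@H](Cc2ccccc2)CSC1=S | intermediate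
5 | (2R,3S)-2-methyl-3-(triethylsilyloxy)butanal | C[C@H](O[Si](CC)(CC)CC)[C@@H](C)C=O | intermediate
6 | (4S)-4-benzyl-3-propanoyl-1,3-oxazolidin-2-one | CCC(=O)N1[C@@H](Cc2ccccc2)COC1=O | starting material
7 | propanal | CCC=O | starting material
8 | (4S)-4-benzyl-3-[(2S,3R)-3-hydroxy-2-methylpentanoyl]-1,3-oxazolidin-2-one | CC[C@@H](O)[C@H](C)C(=O)N1[C@@H](Cc2ccccc2)COC1=O | intermediate
9 | (4S)-4-benzyl-3-[(2S)-2-methyl-3-oxopentanoyl]-1,3-oxazolidin-2-one | CCC(=O)[C@H](C)C(=O)N1[C@@H](Cc2ccccc2)COC1=O | intermediate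
10 | (4S)-4-benzyl-3-[(2S,4S,5R,6S,7S)-5-hydroxy-2,4,6-trimethyl-3-oxo-7-(triethylsilyloxy)octanoyl]-1,3-oxazolidin-2-one | C[C@H](O[Si](CC)(CC)CC)[C@@H](C)[C@@H](O)[C@H](C)C(=O)[C@H](C)C(=O)N1[C@@H](Cc2ccccc2)COC1=O | intermediate
11 | (4S)-4-benzyl-3-[(2S,4S,5R,6S,7S)-5-acetoxy-2,4,6-trimethyl-3-oxo-7-(triethylsilyloxy)octanoyl]-1,3-oxazolidin-2-one | C[C@H](O[Si](CC)(CC)CC)[C@@H](C)[C@@H](OC(C)=O)[C@H](C)C(=O)[C@H](C)C(=O)N1[C@@H](Cc2ccccc2)COC1=O | intermediate
12 | (4S)-4-benzyl-3-[(2S)-2-[(2S,3S,4R,5R,6S)-4-acetoxy-2-hydroxy-3,5,6-trimethyloxan-2-yl]propanoyl]-1,3-oxazolidin-2-one (hemiketal) | O[C@@]1(O[C@@H](C)[C@@H](C)[C@@H](OC(C)=O)[C@@H]1C)[C@H](C)C(=O)N2[C@@H](Cc3ccccc3)COC2=O | intermediate (not isolated)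
13 | (4S)-4-benzyl-3-[(2S)-2-[(2S,3S,4R,5R,6S)-4-acetoxy-2-methoxy-3,5,6-trimethyloxan-2-yl]propanoyl]-1,3-oxazolidin-2-one | CO[C@@]1(O[C@@H](C)[C@@H](C)[C@@H](OC(C)=O)[C@@H]1C)[C@H](C)C(=O)N2[C@@H](Cc3ccccc3)COC2=O | intermediate
14 | (2S,3S,4R,5R,6S)-2-methoxy-3,5,6-trimethyl-2-[(2R)-1-oxopropan-2-yl]oxan-4-yl acetate | CO[C@@]1(O[C@@H](C)[C@@H](C)[C@@H](OC(C)=O)[C@@H]1C)[C@H](C)C=O | intermediate
15 | (4S)-4-benzyl-3-[(2S,4R,5R,6R)-6-[(2R,3S,4R,5R,6S)-4-acetoxy-2-methoxy-3,5,6-trimethyloxan-2-yl]-5-hydroxy-2,4-dimethyl-3-oxoheptanoyl]-1,3-oxazolidin-2-one | CO[C@@]1(O[C@@H](C)[C@@H](C)[C@@H](OC(C)=O)[C@@H]1C)[C@H](C)[C@H](O)[C@@H](C)C(=O)[C@H](C)C(=O)N2[C@@H](Cc3ccccc3)COC2=O | intermediate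
16 | (2S,3S,4R,5R,6S)-2-[(1R)-1-[(2R,3R)-4-hydroxy-3,5-dimethyl-6-oxo-3,6-dihydro-2H-pyran-2-yl]ethyl]-2-methoxy-3,5,6-trimethyloxan-4-yl acetate (β-keto-δ-lactone, enol form) | CO[C@@]1(O[C@@H](C)[C@@H](C)[C@@H](OC(C)=O)[C@@H]1C)[C@H](C)[C@@H]2OC(=O)C(C)=C(O)[C@@H]2C | intermediate (not isolated)
17 | O-trimethylsilyl enol ether of 16 (4-trimethylsilyloxy-dihydropyranone) | CO[C@@]1(O[C@@H](C)[C@@H](C)[C@@H](OC(C)=O)[C@@H]1C)[C@H](C)[C@@H]2OC(=O)C(C)=C(O[Si](C)(C)C)[C@@H]2C | intermediate (not isolated)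
18 | cyclic C7 oxocarbenium triflate formed from 17 by loss of methoxide | C[C@H]([C@@H]1OC(=O)C(C)=C(O[Si](C)(C)C)[C@@H]1C)C2=[O+][C@@H](C)[C@@H](C)[C@@H](OC(C)=O)[C@@H]2C.[O-]S(=O)(=O)C(F)(F)F | intermediate (not isolated)
19 | (4R)-4'-acetoxy-3',4,5',6,6',7-hexamethylspiro[2-oxabicyclo[2.2.2]octane-8,2'-oxane]-3,5-dione (C4 epimer of the target) | CC(=O)O[C@@H]1[C@H](C)[C@H](C)O[C@]2([C@H](C)[C@@H]3OC(=O)[C@@]2(C)C(=O)[C@@H]3C)[C@H]1C | intermediate
20 | CNP0257416.2, (4R,6S)-4'-acetoxy-3',4,5',6,6',7-hexamethylspiro[2-oxabicyclo[2.2.2]octane-8,2'-oxane]-3,5-dione | CC(=O)O[C@@H]1[C@H](C)[C@H](C)O[C@]2([C@H](C)[C@@H]3OC(=O)[C@@]2(C)C(=O)[C@H]3C)[C@H]1C | target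

**Step count and risks**

Total steps: 12. Longest linear sequence: 10 (steps 1, 2, 3, 6, 7, 8, 9, 10, 11, 12).

Most likely to fail, first: step 11. The oxocarbenium ion may lose a proton to give enol ethers (which would scramble C6 or C8), the C7 epimer may form, or the bicyclic transition state may be too strained. The fallback reverses the order of ring closure, carbocycle before lactone. It sets out from 15. TESOTf and 2,6-lutidine give the 5-O-triethylsilyl ether F1. LiSEt in THF at 0 °C exchanges the auxiliary for a thioester and gives the β-keto thioester F2, whose C2 enolises freely. Et3N and TMSOTf then close only the six-membered carbocycle through a chair transition state and give the spiro cyclohexanone thioester F3. HF·pyridine removes the silyl group and the freed 5-OH lactonises onto the thioester (AgOCOCF3 if needed), which comes back to the route at 19.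

Second: step 12, together with the choice in step 10 to form C4 as the wrong epimer. The preference for the (4S) epimer is estimated at only about 4:1, and acid may also trigger β-elimination or reversible opening of the C2–C7 bond. The fallback sets C4 kinetically by a reagent-controlled anti aldol, which is needed because an E-enolate would otherwise add to 14 in the Felkin sense. It sets out from 14. The boron enolate of purchased (R)-2-(benzoyloxy)pentan-3-one F4, made with (c-Hex)2BCl and Me2NEt, adds to 14 and gives the 4,5-anti-5,6-anti adduct F5. CDI gives the imidazole-1-carboxylate F6. SmI2 cleaves the α-benzoyloxy ketone to the trivalent samarium enolate, which is acylated intramolecularly by the carbamate carbonyl and gives lactone F7, the C4 epimer of 16 with C1 supplied by CDI. Et3N and TMSOTf as in step 11 then give 20 directly, so this comes back to the route at 20.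

Third: step 9. The imide is hindered by the neighbouring ketal carbon and may react slowly or be over-reduced. The fallback is a two-stage redox sequence through the alcohol. It sets out from 13. NaBH4 in THF/H2O gives the primary alcohol F8 and leaves the acetate intact, and Dess–Martin periodinane in CH2Cl2 oxidises F8, which comes back to the route at 14.

Further compounds
F1 | step 11 | 5-O-triethylsilyl ether of 15 | CO[C@@]1(O[C@@H](C)[C@@H](C)[C@@H](OC(C)=O)[C@@H]1C)[C@H](C)[C@H](O[Si](CC)(CC)CC)[C@@H](C)C(=O)[C@H](C)C(=O)N2[C@@H](Cc3ccccc3)COC2=O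
F2 | step 11 | S-ethyl β-keto thioester (auxiliary of F1 replaced by SEt; C2 labile) | CO[C@@]1(O[C@@H](C)[C@@H](C)[C@@H](OC(C)=O)[C@@H]1C)[C@H](C)[C@H](O[Si](CC)(CC)CC)[C@@H](C)C(=O)[C@H](C)C(=O)SCC
F3 | step 11 | spiro cyclohexanone thioester (C2–C7 bond formed; 5-O-TES; lactone open) | CC(=O)O[C@@H]1[C@H](C)[C@H](C)O[C@]2([C@H](C)[C@H](O[Si](CC)(CC)CC)[C@@H](C)C(=O)[C@]2(C)C(=O)SCC)[C@H]1C
F4 | step 12 | (R)-2-(benzoyloxy)pentan-3-one | CCC(=O)[C@@H](C)OC(=O)c1ccccc1
F5 | step 12 | (2R,4S,5R,6R)-6-[(2R,3S,4R,5R,6S)-4-acetoxy-2-methoxy-3,5,6-trimethyloxan-2-yl]-5-hydroxy-4-methyl-3-oxoheptan-2-yl benzoate | CO[C@@]1(O[C@@H](C)[C@@H](C)[C@@H](OC(C)=O)[C@@H]1C)[C@H](C)[C@H](O)[C@H](C)C(=O)[C@@H](C)OC(=O)c2ccccc2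
F6 | step 12 | 5-O-(imidazol-1-ylcarbonyl) derivative of F5 | CO[C@@]1(O[C@@H](C)[C@@H](C)[C@@H](OC(C)=O)[C@@H]1C)[C@H](C)[C@H](OC(=O)n2ccnc2)[C@H](C)C(=O)[C@@H](C)OC(=O)c3ccccc3
F7 | step 12 | C4 epimer of lactone 16 (4,5-trans β-keto-δ-lactone, enol form) | CO[C@@]1(O[C@@H](C)[C@@H](C)[C@@H](OC(C)=O)[C@@H]1C)[C@H](C)[C@@H]2OC(=O)C(C)=C(O)[C@H]2C
F8 | step 9 | (2R,3S,4R,5R,6S)-2-[(2R)-1-hydroxypropan-2-yl]-2-methoxy-3,5,6-trimethyloxan-4-yl acetate | CO[C@@]1(O[C@@H](C)[C@@H](C)[C@@H](OC(C)=O)[C@@H]1C)[C@H](C)CO
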